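I began from 14.6: the contact time of 10 min divided by the time Z and J take to meet, the pairing number N (a Damköhler number for a second-order loss).

| flask | L | Q | remark | time |
|---|---|---|---|---|
| winter | 0.80 M | 0.76 M | run made earlier |  |
| noon | 0.80 M | 0.38 M | run made earlier |  |
| dawn | 0.80 M | 0.57 M | run made earlier |  |
| Tuesday's | 0.80 M | 0.760 M (fed, over 5.00 min) | a stirred flask in which Q is dosed at a steady rate over 5.00 min without added volume, worked up at 10 min | 10 min |
| Sunday's | 0.80 M (fed, over 5.00 min) | 0.760 M | all but L at the start; L goes in evenly over 5.00 min, the run ends at 10 min | 10 min |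
| Saturday's | 0.80 M | 0.760 M | a closed flask charged with all of it at once and left for 10 min | 10 min |
| Thursday's | 0.80 M | 0.760 M | one stirred flow tank at steady state, fed with the mixture as stated, mean residence time 10 min |  |

| run | time / min | Z / % | L / % |
|---|---|---|---|
| winter | 0.500 | 40.9 | 32.4 |
| winter | 0.833 | 33.3 | 29.7 |
| winter | 1.50 | 23.9 | 26.2 |
| winter | 3.00 | 16.0 | 16.8 |
| winter | 6.00 | 9.2 | 12.4 |
| noon | 0.500 | 25.9 | 63.5 |
| noon | 1.50 | 18.5 | 59.5 |
| noon | 3.00 | 13.9 | 55.7 |
| noon | 4.00 | 10.2 | 54.6 |
| noon | 6.00 | 7.5 | 53.4 |
| dawn | 0.500 | 36.0 | 48.3 |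
| dawn | 0.833 | 28.6 | 45.8 |
| dawn | 1.50 | 21.5 | 40.5 |
| dawn | 3.00 | 14.1 | 36.3 |
| dawn | 6.00 | 9.4 | 32.1 |

(standard deviation of a reading: 1 percentage point)

- percent here means L units held: one E counts as two
- the stated concentrations are those of everything mixed, before any reaction; amounts are the same in each set-up
- steps thought possible: L + Q -> Z + J; 2 L -> E; Z + J -> G; Q <-> D
- the feed brings no volume worth counting
- the earlier runs were made in a closed, stirred flask

- the set-up with the highest amount of Z at the outlet or at the end, in percent of the L put in ("none" if the first two lie within 2 percentage points) (Tuesday's / Sunday's / Saturday's / Thursday's / none)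
- amount of Z at the outlet or at the end, in percent of the L put in, Tuesday's
- amount of Z at the outlet or at the end, in percent of the L put in, Sunday's
- amount of Z at the outlet or at the end, in percent of the L put in, Saturday's
- amount of Z at the outlet or at the end, in percent of the L put in, Thursday's

Two times went into it. L + Q gives Z and J in equal amounts, and Z + J takes them away together as G, so the reciprocal of Z should climb in a straight line. The making was quick: in the winter run, charged as Saturday's flask is, L read 32.4 % by 0.500 min, far earlier than the contact time. From that run's first and last Z readings I read a slope of 1.91 /M/min, with the later trickle of L folded in. Q, the limiting reagent, is charged at less than L, so I counted the Z made as 0.760 M, and the pairing time came to 0.687 min.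

Let y be Z as a share of the Q charge; the charge ratio turns it into percent of L.

Closed, Saturday's: y = 1/(1 + N), giving 6.11 %

Fed, Tuesday's and Sunday's, with N shortened by half the dosing time: 7.97 %

Tank, Thursday's: N·y·y + y = 1, giving 21.9 %

The forecast gave 12.3 % for Tuesday's, 12.8 % for Sunday's, 6.6 % for Saturday's and 18.8 % for Thursday's, and named Thursday's: “The tank keeps Z dilute”. My fed figure stood below its two and my tank above its own, with the same winner.

The flasks gave 9.17 % for Tuesday's, 10.6 % for Sunday's, 6.58 % for Saturday's and 15.5 % for Thursday's, so Thursday's led.

    L + Q → Z + J (k = 0.220 /M/s)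
    2 L → E (k = 3.70 × 10⁻⁵ /M/s)
    Z + J → G (k = 0.0540 /M/s)
    Q ⇌ D (K = 4.50, k = 0.0510 /s)

Thursday's tank held less G, 62.6 %, than Saturday's flask, 84.5 %. Run backwards, Saturday's Z returns a pairing number of 13.4 against my 14.6.

Saturday's flask read at 40 min has N stretched to 58.4, which gives 1.60 %. The computed result there is 1.57 %.

All runs are calculated with constants of no real substance; the scatter is artificial.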